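## Retrosynthetic overview

1. Feature: ring A carries oxygen on C5, C6 and C7 in a row and hydrogen on C8. This O/O/O/H sequence is the C1(=O)–C2(OMe)=C3(OMe)–C4(H) chain of a squarate-derived cyclobutenone laid across the C4a–C8a bond of pyranone ring C.
2. Endgame: agecorynin G comes from O-methylation of a chelated 5-OH and hydrogenolysis of a 3'-O-benzyl group.
3. Key disconnection: C8–C8a (palladium-catalysed coupling of a stannane and an allylic chloride) and C4a–C5 (ring opening to a dienylketene, then six-electron closure). These lead back to a 2-aryl-6-stannyl-4-pyranone and 4-chloro-2,3-dimethoxycyclobutenone, the latter two steps from dimethyl squarate.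
4. Ring C: aroyl chloride plus the enolate of 4-methoxybut-3-en-2-one, then acid closure. Tin is installed by C6–H → C6–Zn → C6–I → C6–Sn.
5. Ring B: mirror-symmetric 2,6-dimethoxyphenol is benzylated and formylated (one possible outcome). It is then brominated at C5, steered by CHO and 2-OMe, and methoxylated. Order of rings: B (bought), C, A.

Key step: step 12

Remark: the target is achiral. The cyclobutenone partners and the cascade intermediates that hold one sp3 stereocentre are racemic, and that centre disappears on aromatisation.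

## Route

**Step 1**
Reactants: 1 2,6-dimethoxyphenol
Product: 2 2-(benzyloxy)-1,3-dimethoxybenzene
Conditions: BnBr, K2CO3, DMF, 60 °C
Reagents that add atoms: benzyl bromide, BrCc1ccccc1
Why: Williamson ether synthesis, in which the phenoxide displaces the benzylic bromide by SN2 and the benzyl group masks the future 3'-OH until the last step.

**Step 2**
Reactants: 2 2-(benzyloxy)-1,3-dimethoxybenzene
Product: 4 3-(benzyloxy)-2,4-dimethoxybenzaldehyde, via aryl iminium chloride 3 (not isolated)
Conditions: POCl3, DMF, 0 → 75 °C; then ice–water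
Reagents that add atoms: N,N-dimethylformamide, CN(C)C=O; water, O
Why: Vilsmeier–Haack formylation, which in pyrogallol triethers goes para to a flanking methoxy group rather than para to the twisted central ether, and the two such positions of the symmetric substrate are equivalent, so one aldehyde should result.

**Step 3**
Reactants: 4 3-(benzyloxy)-2,4-dimethoxybenzaldehyde
Product: 5 3-(benzyloxy)-5-bromo-2,4-dimethoxybenzaldehyde
Conditions: NBS, MeCN, rt
Reagents that add atoms: N-bromosuccinimide, O=C1CCC(=O)N1Br
Why: Electrophilic aromatic bromination, directed to C5 because it is ortho to 4-OMe, para to 2-OMe and meta to CHO, whereas C6 lies ortho to CHO and is activated only by the out-of-plane 3-benzyloxy group.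

**Step 4**
Reactants: 5 3-(benzyloxy)-5-bromo-2,4-dimethoxybenzaldehyde
Product: 6 3-(benzyloxy)-2,4,5-trimethoxybenzaldehyde
Conditions: NaOMe, CuBr (10 mol %), DMF–MeOH, 110 °C
Reagents that add atoms: sodium methoxide, C[O-].[Na+]
Why: Ullmann-type copper-catalysed methoxylation of an aryl bromide, which tolerates non-enolisable benzaldehydes and benzyl aryl ethers.

**Step 5**
Reactants: 6 3-(benzyloxy)-2,4,5-trimethoxybenzaldehyde
Product: 7 3-(benzyloxy)-2,4,5-trimethoxybenzoic acid
Conditions: NaClO2, NaH2PO4, 2-methylbut-2-ene, t-BuOH–H2O, rt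
Reagents that add atoms: sodium chlorite, [Na+].[O-]Cl=O
Why: Pinnick oxidation, in which the alkene scavenger removes hypochlorous acid before it can chlorinate the electron-rich ring.

**Step 6**
Reactants: 7 3-(benzyloxy)-2,4,5-trimethoxybenzoic acid
Product: 8 3-(benzyloxy)-2,4,5-trimethoxybenzoyl chloride
Conditions: (COCl)2, DMF (cat.), CH2Cl2, 0 °C → rt; evaporate
Reagents that add atoms: oxalyl chloride, O=C(Cl)C(=O)Cl
Why: Acid chloride formation by DMF-catalysed activation with oxalyl chloride, mild enough for the ethers and leaving only gaseous by-products.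

**Step 7**
Reactants: 8 3-(benzyloxy)-2,4,5-trimethoxybenzoyl chloride; 9 (E)-4-methoxybut-3-en-2-one
Product: 12 2-[3-(benzyloxy)-2,4,5-trimethoxyphenyl]-4H-pyran-4-one, via lithium dienolate 10 (not isolated), via methoxyenone diketone 11 (not isolated)
Conditions: 9 (2.1 equiv), LiN(SiMe3)2 (2.1 equiv), THF, −78 °C; 8, −78 °C; 1 M HCl quench; crude in CH2Cl2, CF3CO2H, rt
Reagents that add atoms: none
Why: C-acylation of the kinetic methyl-side lithium enolate of a β-methoxy enone by an aroyl chloride (the second equivalent of enolate takes up the acidic diketone proton), followed by acid-catalysed 6-endo-trig addition of the aryl ketone enol oxygen and loss of methanol, is an established route to 2-substituted 4-pyranones.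

**Step 8**
Reactants: 12 2-[3-(benzyloxy)-2,4,5-trimethoxyphenyl]-4H-pyran-4-one
Product: 14 2-[3-(benzyloxy)-2,4,5-trimethoxyphenyl]-6-iodo-4H-pyran-4-one, via bis(pyranonyl)zinc 13 (not isolated)
Conditions: TMP2Zn·2MgCl2·2LiCl (0.6 equiv; TMP = 2,2,6,6-tetramethylpiperidid-1-yl), THF, −30 °C; I2, −30 °C → rt
Reagents that add atoms: iodine, [I][I]
Why: Lewis-acid-assisted C–H zincation with a hindered zinc amide followed by iodinolysis, in which MgCl2 occupies the C4 carbonyl so that the base is not guided to C3 or C5 and removes the most acidic proton, at C6 next to the ring oxygen, as is known for C2 of chromones, while ring B and the benzylic CH2 are left alone.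

**Step 9**
Reactants: 14 2-[3-(benzyloxy)-2,4,5-trimethoxyphenyl]-6-iodo-4H-pyran-4-one
Product: 15 2-[3-(benzyloxy)-2,4,5-trimethoxyphenyl]-6-(tributylstannyl)-4H-pyran-4-one
Conditions: (Bu3Sn)2 (1.5 equiv), Pd(PPh3)4 (5 mol %), toluene, 100 °C
Reagents that add atoms: hexabutylditin, CCCC[Sn](CCCC)(CCCC)[Sn](CCCC)(CCCC)CCCC
Why: Palladium-catalysed stannylation of an sp2 iodide with a ditin (oxidative addition, tin-to-palladium transfer, reductive elimination), favoured here by the easy insertion into a vinylogous acyl iodide and kept clear of homocoupling by excess ditin.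

**Step 10**
Reactants: 16 dimethyl squarate
Product: 17 4-hydroxy-2,3-dimethoxycyclobut-2-en-1-one (racemic)
Conditions: LiAlH(OtBu)3 (1.05 equiv), THF, −78 → 0 °C; pH 7 buffer
Reagents that add atoms: none
Why: Chemoselective 1,2-reduction of one squarate carbonyl by a bulky mild hydride, which stops at the monoalcohol because the remaining carbonyl is a vinylogous ester, and the new stereocentre is formed racemic and is erased in step 12.

**Step 11**
Reactants: 17 4-hydroxy-2,3-dimethoxycyclobut-2-en-1-one
Product: 18 4-chloro-2,3-dimethoxycyclobut-2-en-1-one (racemic)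
Conditions: PPh3, CCl4, CH2Cl2, 0 °C → rt; used at once
Reagents that add atoms: carbon tetrachloride, ClC(Cl)(Cl)Cl
Why: Appel reaction, chosen because its neutral water-free medium replaces the activated allylic hydroxyl by chloride without the aqueous acid that turns 4-hydroxy-2,3-dialkoxycyclobutenones into cyclobutenediones, and the configuration is irrelevant since the material is racemic.

**Step 12**
Reactants: 15 2-[3-(benzyloxy)-2,4,5-trimethoxyphenyl]-6-(tributylstannyl)-4H-pyran-4-one; 18 4-chloro-2,3-dimethoxycyclobut-2-en-1-one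
Product: 22 2-[3-(benzyloxy)-2,4,5-trimethoxyphenyl]-5-hydroxy-6,7-dimethoxy-4H-chromen-4-one (3'-O-benzyl-5-O-demethyl agecorynin G), via pyranonylcyclobutenone 19 (not isolated), via dienylketene 20 (not isolated), via keto tautomer 21 (not isolated)
Conditions: 18 (1.3 equiv), PdCl2(PhCN)2 (5 mol %), tris(2-furyl)phosphine (10 mol %), dioxane, 50 °C, then 100 °C
Reagents that add atoms: none
Why: Proposed new method: zerovalent palladium, formed in the flask from PdCl2(PhCN)2, inserts into the allylic C4–Cl bond of 18, the pyranonyl group moves from tin to palladium, and reductive elimination at the CH terminus of the oxocyclobutenyl ligand (the other terminus is a fully substituted C–OMe carbon) forms C8–C8a and gives 19. On heating, 19 opens by a conrotatory four-electron process to a dienylketene, and because this opening is reversible the isomer with the pyranonyl group turned away from the ketene falls back to 19 while isomer 20, with the two groups cis on the C7=C8 bond, is drained forward. Ring A is closed by a thermal disrotatory six-electron electrocyclisation of the C5=C6 ketene, C7=C8 and C8a=C4a double bonds, in which the electrophilic ketene carbon C5 bonds to C4a, the nucleophilic α-carbon of the vinylogous ester in ring C, and enolisation of 21 to the chelated phenol 22 makes the cascade irreversible. The closest known reaction type is the palladium-catalysed coupling of 4-chlorocyclobutenones with aryl, alkenyl and 2-heteroaryl stannanes followed by thermal benzannulation to phenols; a 4-pyranon-6-yl stannane and a pyranone C=C bond as the third π component have not been used. No stereocentre survives: C4 of 19 and C4a of 21 are racemic and become sp2 carbons of ring A. The selectivity needed is positional (oxygen on C5, C6 and C7, hydrogen on C8), and it is secured by the fixed order C1(=O), C2(OMe), C3(OMe), C4(H) in the four-membered ring together with the fact that C4a is the only ring carbon next to the tin-bearing C8a.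

**Step 13**
Reactants: 22 2-[3-(benzyloxy)-2,4,5-trimethoxyphenyl]-5-hydroxy-6,7-dimethoxy-4H-chromen-4-one
Product: 23 2-[3-(benzyloxy)-2,4,5-trimethoxyphenyl]-5,6,7-trimethoxy-4H-chromen-4-one (3'-O-benzyl agecorynin G)
Conditions: Me2SO4 (excess), K2CO3, acetone, reflux
Reagents that add atoms: dimethyl sulfate, COS(=O)(=O)OC
Why: Williamson-type O-methylation of the only free hydroxyl, for which excess reagent and reflux overcome the hydrogen bond of the 5-OH to the C4 carbonyl, as is usual for 5-hydroxyflavones.

**Step 14**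
Reactants: 23 2-[3-(benzyloxy)-2,4,5-trimethoxyphenyl]-5,6,7-trimethoxy-4H-chromen-4-one
Product: 24 agecorynin G, 2-(3-hydroxy-2,4,5-trimethoxyphenyl)-5,6,7-trimethoxy-4H-chromen-4-one
Conditions: H2 (1 atm), Pd/C, EtOAc–MeOH, rt
Reagents that add atoms: none
Why: Catalytic hydrogenolysis of a benzyl aryl ether, which at ambient pressure and temperature should leave the conjugated C2=C3 bond and the carbonyl of the flavone untouched.

## Compound list

1 | 2,6-dimethoxyphenol | COc1cccc(OC)c1O | starting material
2 | 2-(benzyloxy)-1,3-dimethoxybenzene | COc1cccc(OC)c1OCc1ccccc1 | intermediate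
3 | [3-(benzyloxy)-2,4-dimethoxybenzylidene]dimethyliminium chloride | C[N+](C)=Cc1ccc(OC)c(OCc2ccccc2)c1OC.[Cl-] | intermediate
4 | 3-(benzyloxy)-2,4-dimethoxybenzaldehyde | COc1ccc(C=O)c(OC)c1OCc1ccccc1 | intermediate
5 | 3-(benzyloxy)-5-bromo-2,4-dimethoxybenzaldehyde | COc1c(Br)cc(C=O)c(OC)c1OCc1ccccc1 | intermediate
6 | 3-(benzyloxy)-2,4,5-trimethoxybenzaldehyde | COc1cc(C=O)c(OC)c(OCc2ccccc2)c1OC | intermediate
7 | 3-(benzyloxy)-2,4,5-trimethoxybenzoic acid | COc1cc(C(=O)O)c(OC)c(OCc2ccccc2)c1OC | intermediate
8 | 3-(benzyloxy)-2,4,5-trimethoxybenzoyl chloride | COc1cc(C(=O)Cl)c(OC)c(OCc2ccccc2)c1OC | intermediate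
9 | (E)-4-methoxybut-3-en-2-one | CO/C=C/C(C)=O | starting material
10 | lithium (E)-4-methoxybuta-1,3-dien-2-olate | [Li+].C=C([O-])/C=C/OC | intermediate
11 | (E)-1-[3-(benzyloxy)-2,4,5-trimethoxyphenyl]-5-methoxypent-4-ene-1,3-dione | CO/C=C/C(=O)CC(=O)c1cc(OC)c(OC)c(OCc2ccccc2)c1OC | intermediate
12 | 2-[3-(benzyloxy)-2,4,5-trimethoxyphenyl]-4H-pyran-4-one | COc1cc(-c2cc(=O)cco2)c(OC)c(OCc2ccccc2)c1OC | intermediate
13 | bis{6-[3-(benzyloxy)-2,4,5-trimethoxyphenyl]-4-oxo-4H-pyran-2-yl}zinc | COc1cc(-c2cc(=O)cc([Zn]c3cc(=O)cc(-c4cc(OC)c(OC)c(OCc5ccccc5)c4OC)o3)o2)c(OC)c(OCc2ccccc2)c1OC | intermediate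
14 | 2-[3-(benzyloxy)-2,4,5-trimethoxyphenyl]-6-iodo-4H-pyran-4-one | COc1cc(-c2cc(=O)cc(I)o2)c(OC)c(OCc2ccccc2)c1OC | intermediate
15 | 2-[3-(benzyloxy)-2,4,5-trimethoxyphenyl]-6-(tributylstannyl)-4H-pyran-4-one | CCCC[Sn](CCCC)(CCCC)c1cc(=O)cc(-c2cc(OC)c(OC)c(OCc3ccccc3)c2OC)o1 | intermediate
16 | dimethyl squarate (3,4-dimethoxycyclobut-3-ene-1,2-dione) | COC1=C(OC)C(=O)C1=O | starting material
17 | 4-hydroxy-2,3-dimethoxycyclobut-2-en-1-one (racemic) | COC1=C(OC)C(O)C1=O | intermediate
18 | 4-chloro-2,3-dimethoxycyclobut-2-en-1-one (racemic) | COC1=C(OC)C(Cl)C1=O | intermediate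
19 | 4-{6-[3-(benzyloxy)-2,4,5-trimethoxyphenyl]-4-oxo-4H-pyran-2-yl}-2,3-dimethoxycyclobut-2-en-1-one (racemic) | COC1=C(OC)C(c2cc(=O)cc(-c3cc(OC)c(OC)c(OCc4ccccc4)c3OC)o2)C1=O | intermediate
20 | 2,3-dimethoxy-4-{6-[3-(benzyloxy)-2,4,5-trimethoxyphenyl]-4-oxo-4H-pyran-2-yl}buta-1,3-dien-1-one, pyranonyl group cis to the ketene carbon chain | COC(=C=O)/C(OC)=C\c1cc(=O)cc(-c2cc(OC)c(OC)c(OCc3ccccc3)c2OC)o1 | intermediate
21 | 2-[3-(benzyloxy)-2,4,5-trimethoxyphenyl]-6,7-dimethoxy-4aH-chromene-4,5-dione (racemic keto tautomer) | COC1=C(OC)C(=O)C2C(=O)C=C(c3cc(OC)c(OC)c(OCc4ccccc4)c3OC)OC2=C1 | intermediate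
22 | 2-[3-(benzyloxy)-2,4,5-trimethoxyphenyl]-5-hydroxy-6,7-dimethoxy-4H-chromen-4-one | COc1cc(-c2cc(=O)c3c(O)c(OC)c(OC)cc3o2)c(OC)c(OCc2ccccc2)c1OC | intermediate
23 | 2-[3-(benzyloxy)-2,4,5-trimethoxyphenyl]-5,6,7-trimethoxy-4H-chromen-4-one | COc1cc(-c2cc(=O)c3c(OC)c(OC)c(OC)cc3o2)c(OC)c(OCc2ccccc2)c1OC | intermediate
24 | agecorynin G | COc1cc(-c2cc(=O)c3c(OC)c(OC)c(OC)cc3o2)c(OC)c(O)c1OC | target

## Step count and risks

Total step count: 14. The longest linear sequence is 12 steps (steps 1–9, then 12–14). The squarate branch (steps 10 and 11) has 2 steps.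

**Step 12.**
- Transfer of the electron-poor pyranonyl group from tin to palladium may be slower than thermal decay of the chloride (ionisation and loss of a methyl group) or than protodestannylation.
- The ketene may also be consumed by dimerisation before it closes onto the weakly nucleophilic pyranone double bond.
- The fallback uses the classical chalcone route and sets out from aldehyde 6.
- Claisen–Schmidt condensation of 6 with purchased 1-(6-hydroxy-2,3,4-trimethoxyphenyl)ethanone (KOH, EtOH, rt) should give (E)-3-[3-(benzyloxy)-2,4,5-trimethoxyphenyl]-1-(6-hydroxy-2,3,4-trimethoxyphenyl)prop-2-en-1-one F1.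
- Oxidative cyclisation of this 2'-hydroxychalcone (I2 cat., DMSO, 130 °C) closes ring C and comes back to the route at 23.
- Any loss of the 5-O-methyl group under these conditions only leads to 22, which is also on the route.

**Step 11.**
- The activated alcohol may ionise to the methoxy-stabilised oxocyclobutenyl cation.
- Chloride could then attack a methyl group, or it could migrate allylically.
- The chloride may also decompose on concentration.
- The fallback sets out from 17 and avoids a halide altogether.
- Acetylation under basic, non-ionising conditions (Ac2O, pyridine, DMAP, 0 °C) should give the storable allylic ester 4-acetoxy-2,3-dimethoxycyclobut-2-en-1-one F2.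
- F2 is ionised only by zerovalent palladium in an allylic ester–stannane coupling with 15 (Pd2(dba)3, LiCl, DMF, 50 °C, then 100 °C).
- The same cascade follows, and the fallback comes back to the route at 22.

**Step 8.**
- Metalation may occur at C3 or C5 next to the carbonyl instead of at C6.
- The amide may add in conjugate fashion and open the pyranone ring.
- The fallback sets out from 8 and builds the C6 leaving group into ring C instead of relying on C–H metalation.
- The lithium enolate of purchased 4,4-bis(methylthio)but-3-en-2-one (LiN(iPr)2, THF, −78 °C) is acylated with 8 to give 1-[3-(benzyloxy)-2,4,5-trimethoxyphenyl]-5,5-bis(methylthio)pent-4-ene-1,3-dione F3.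
- Acid closure with loss of methanethiol (CF3CO2H, toluene, heat) gives 2-[3-(benzyloxy)-2,4,5-trimethoxyphenyl]-6-(methylthio)-4H-pyran-4-one F4.
- Oxidation (mCPBA, CH2Cl2, 0 °C) gives 2-[3-(benzyloxy)-2,4,5-trimethoxyphenyl]-6-(methylsulfonyl)-4H-pyran-4-one F5.
- Radical stannyl-desulfonylation (Bu3SnH, AIBN, toluene, 90 °C) then replaces the sulfonyl group by tin.
- In that step the stannyl radical adds at C6 to give a carbonyl-stabilised radical at C5, which expels the sulfonyl radical.
- The fallback comes back to the route at 15.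

## Further compounds

F1 | step 12 | (E)-3-[3-(benzyloxy)-2,4,5-trimethoxyphenyl]-1-(6-hydroxy-2,3,4-trimethoxyphenyl)prop-2-en-1-one | COc1cc(O)c(C(=O)/C=C/c2cc(OC)c(OC)c(OCc3ccccc3)c2OC)c(OC)c1OC
F2 | step 11 | 4-acetoxy-2,3-dimethoxycyclobut-2-en-1-one (racemic) | COC1=C(OC)C(OC(C)=O)C1=O
F3 | step 8 | 1-[3-(benzyloxy)-2,4,5-trimethoxyphenyl]-5,5-bis(methylthio)pent-4-ene-1,3-dione | CSC(SC)=CC(=O)CC(=O)c1cc(OC)c(OC)c(OCc2ccccc2)c1OC
F4 | step 8 | 2-[3-(benzyloxy)-2,4,5-trimethoxyphenyl]-6-(methylthio)-4H-pyran-4-one | CSc1cc(=O)cc(-c2cc(OC)c(OC)c(OCc3ccccc3)c2OC)o1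
F5 | step 8 | 2-[3-(benzyloxy)-2,4,5-trimethoxyphenyl]-6-(methylsulfonyl)-4H-pyran-4-one | CS(=O)(=O)c1cc(=O)cc(-c2cc(OC)c(OC)c(OCc3ccccc3)c2OC)o1
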